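Start with an easy step: a substrate meets free catalyst and becomes catalyst intermediate. That intermediate then has two exits. It can release target and free catalyst, or two intermediates can join as spent catalyst, with their substrates locked inside.

| flask | substrate | free catalyst | remark | time |
|---|---|---|---|---|
| epsilon | 2 M | 140 mM | run made earlier |  |
| gamma | 2 M | 1000 mM | run made earlier |  |
| spring | 2.0 M | 200 mM |  | 50 min |
| dusk | 2.0 M | 400 mM |  | 50 min |
| dawn | 2.0 M | 800 mM |  | 50 min |
| winter | 2.0 M | 1500 mM |  | 50 min |

| run | time / min | target / % |
|---|---|---|
| epsilon | 10.0 | 11 |
| epsilon | 20.0 | 14 |
| epsilon | 30.0 | 18 |
| epsilon | 40.0 | 20 |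
| epsilon | 50.0 | 21 |
| gamma | 4.00 | 21 |
| gamma | 12.0 | 27 |
| gamma | 25.0 | 35 |
| gamma | 40.0 | 41 |
| gamma | 50.0 | 43 |

(each reading ± 1.5 percentage points)

- amount of target at the end, in percent of the substrate charged for spring, dusk, dawn, winter, in this order
- the course of these numbers from the first flask to the last (falls all the way / falls, then rises / hardly changes / rises, then falls / rises all the way)

- in percentages every species weighs as the substrate in it: one spent catalyst counts as two
- reactions considered so far: 2 catalyst intermediate -> spent catalyst; substrate + free catalyst -> catalyst intermediate; catalyst intermediate -> free catalyst + target
- "hardly changes" means that all values lie within two and a half points (for a concentration: within two and a half percent of the largest)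

Tom and Ines dispute the row. Tom follows the catalyst. Target at the last reading is 21% in epsilon and 43% in gamma, so each ln unit of catalyst charge buys 11 percentage points. Carried on to winter, his line gives 47.5%, and the row rises all the way.

Ines follows the substrate. Let S be the substrate charged and C the catalyst charged. Each catalyst, as intermediate or spent, holds one substrate. With every catalyst holding one, 25.0% of winter's substrate stays outside. She calls this the room, ρ = 1 − C/S: the share of the substrate charged that exceeds the catalyst charged.

Let f be the share of catalyst still free. The balance then gives target plus substrate left = ρ + f·C/S. Winter's room lies below gamma's last reading.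

Tom objects that ρ is a floor for that sum, since free catalyst adds to it. Ines points to gamma: 21% after 4.00 min, yet 43% after 50.0 min. These readings slow early, so she expects little help from f.

Her forecast is 25%, 32%, 39% and 31%, a course that rises, then falls: “So winter should stall near 30%, below dawn.”

The flasks give 24.0%, 30.1%, 38.9% and 35.5%, a course that rises, then falls. Winter ends 3.4 points under dawn. Tom's rising course holds up to the turn at 1100 mM, where target reaches 43.3%, and winter lies past it.

    2 catalyst intermediate → spent catalyst (k = 2.30 L mol⁻¹ min⁻¹)
    substrate + free catalyst → catalyst intermediate (k = 1.20 L mol⁻¹ min⁻¹)
    catalyst intermediate → free catalyst + target (k = 0.500 min⁻¹)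

Winter's target stops at 35.5% because spent catalyst locks substrate: the same flask without that step gives 100%. Substrate is winter's limiting reagent, with 0% left after 50.0 min. So target is the room plus the free catalyst's part: 14.0% of the catalyst stays free, which adds 10 points to 25.0% and gives 35.5%. Dawn's room is 60.0%, and after 500 min its target stands at 57.6% with substrate at 2.54%.

(The earlier runs and the new flask come from a simulation with constants of no real substance; noise was put on by code.)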